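The retrosynthesis uses these ring letters: A is the formyl-bearing arene, B the seven-membered lactone-ether ring, C the central arene, D the dimethylpyranone. It cuts the lactone O–C(=O) bond of ring B, then the aryl–C(=O) and O–CMe2 bonds of ring D. In ring C it cuts the bond shared with ring D, between the carbon bearing the ring D oxygen and the carbon bearing the ring D carbonyl. Last it cuts the vinyl C–O bond that ties the ring A oxygen to a four-membered ring.
Enabling feature: on ring C the lactone oxygen and the ring D oxygen are para. The ether oxygen to ring A is ortho to the lactone oxygen, and the methyl group holds the other ortho position. Read around the ring, this is the substituent map of a 3-aryloxy-4-hydroxy-4-isopropenylcyclobut-2-enone.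
Forward order: ring A is finished first, with its formyl carbon placed ortho to the free hydroxyl of an orsellinate and masked as a dithiane. It is then attached through oxygen to a cyclobutenedione.
Ring C arises by thermal ring expansion, ring B by lactonisation and ring D by chromanone annulation. The ring A phenol is released last.
Stereochemistry: the target is achiral. The carbinol carbons of the reduced squarate and of the cyclobutenone are racemic and are erased again.
Key step: step 8

Remark: diisopropyl squarate is taken as the commercial, soluble form of squaric acid.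

Step 1
Reactants: 1 methyl orsellinate (methyl 2,4-dihydroxy-6-methylbenzoate)
Product: 2 methyl 2-hydroxy-4-methoxy-6-methylbenzoate
Conditions: MeI (1.05 equiv), K2CO3, acetone, reflux
Reagents that add atoms: iodomethane, CI
Why: Williamson etherification in which the 2-hydroxyl, locked in a hydrogen bond to the ester carbonyl, stays untouched, so one equivalent of MeI should alkylate only the more acidic and unhindered 4-hydroxyl and give an acid-proof ether that can still be removed at the end.

Step 2
Reactants: 2 methyl 2-hydroxy-4-methoxy-6-methylbenzoate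
Product: 3 methyl 3-formyl-2-hydroxy-4-methoxy-6-methylbenzoate
Conditions: MgCl2, Et3N, (CH2O)n, MeCN, reflux; then 1 M HCl
Reagents that add atoms: formaldehyde (from paraformaldehyde), C=O
Why: Casnati–Skattebøl ortho-formylation delivers formaldehyde inside the magnesium phenoxide to a carbon ortho to the free hydroxyl, and C3 is the only such carbon left, so the formyl carbon is fixed between the two oxygens now, whereas in the finished tetracycle the ring A position para to the ether oxygen would compete.

Step 3
Reactants: 3 methyl 3-formyl-2-hydroxy-4-methoxy-6-methylbenzoate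
Product: 4 methyl 3-(1,3-dithian-2-yl)-2-hydroxy-4-methoxy-6-methylbenzoate
Conditions: HS(CH2)3SH, BF3·OEt2 (0.2 equiv), CH2Cl2, 0 °C to rt
Reagents that add atoms: propane-1,3-dithiol, SCCCS
Why: BF3-catalysed thioacetalisation gives a mask that, unlike an O,O-acetal beside a free phenol, is stable on isolation and should withstand phenoxide formation, the Grignard reagent, the thermolysis, iodide and carbodiimide.

Step 4
Reactants: 5 diisopropyl squarate (3,4-diisopropoxycyclobut-3-ene-1,2-dione)
Product: 7 3-isopropoxycyclobut-3-ene-1,2-dione, via hydroxycyclobutenone 6 (not isolated)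
Conditions: LiAlH(OtBu)3, THF, −78 to −20 °C; then 6 M HCl, CH2Cl2, rt
Reagents that add atoms: none
Why: Selective 1,2-reduction of one squarate carbonyl by the bulky alkoxyaluminium hydride gives racemic carbinol 6, which in acid loses its hydroxyl in an allylic sense and then propan-2-ol, the established way from a squarate diester to a semisquarate ester.

Step 5
Reactants: 7 3-isopropoxycyclobut-3-ene-1,2-dione
Product: 8 semisquaric acid (3-hydroxycyclobut-3-ene-1,2-dione)
Conditions: 2 M HCl, THF, 40 °C; evaporation, toluene azeotrope
Reagents that add atoms: water, O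
Why: Acid hydrolysis of a vinylogous ester, by addition of water to the alkoxy-bearing carbon and loss of propan-2-ol, should give the strongly acidic, water-soluble semisquaric acid, which is isolated simply by evaporation.

Step 6
Reactants: 8 semisquaric acid; 4 methyl 3-(1,3-dithian-2-yl)-2-hydroxy-4-methoxy-6-methylbenzoate
Product: 10 methyl 3-(1,3-dithian-2-yl)-2-[(3,4-dioxocyclobut-1-en-1-yl)oxy]-4-methoxy-6-methylbenzoate, via semisquaric chloride 9 (not isolated)
Conditions: 8, (COCl)2, DMF (cat.), CH2Cl2, 0 °C to rt, evaporation; 4, NaH, THF, 0 °C, added to 9 in THF at −78 °C, then to 0 °C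
Reagents that add atoms: none
Why: Vilsmeier-type chlorination turns the vinylogous acid into its acid chloride 9, and the sodium phenoxide of 4 then replaces chloride by addition–elimination at the chlorine-bearing carbon (vinylogous O-acylation), a reaction fast enough at low temperature to cope with the flanked, chelated phenol.

Step 7
Reactants: 10 aryl semisquarate from step 6; 11 isopropenylmagnesium bromide
Product: 12 rac-methyl 3-(1,3-dithian-2-yl)-2-{[4-hydroxy-3-oxo-4-(prop-1-en-2-yl)cyclobut-1-en-1-yl]oxy}-4-methoxy-6-methylbenzoate (a 3-aryloxy-4-hydroxy-4-isopropenylcyclobut-2-enone)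
Conditions: 11 (1.05 equiv), THF, −78 °C; pH 7 phosphate buffer at −78 °C; no acidic media on isolation
Reagents that add atoms: none
Why: Grignard 1,2-addition in which the carbonyl attached to the CH carbon is deactivated as a vinylogous ester, so the reagent should attack the ketone attached to the aryloxy-bearing carbon as it does in alkyl semisquarates, the di-ortho-substituted methyl ester and the dithiane being inert at −78 °C, and the new carbinol centre is racemic and disappears in step 8.

Step 8
Reactants: 12 rac-3-aryloxy-4-hydroxy-4-isopropenylcyclobut-2-enone from step 7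
Product: 15 methyl 2-(2,5-dihydroxy-3-methylphenoxy)-3-(1,3-dithian-2-yl)-4-methoxy-6-methylbenzoate, via dienylketene 13 (not isolated), via cyclohexadienone 14 (not isolated)
Conditions: degassed toluene (0.02 M), 110 °C, Ar
Reagents that add atoms: none
Why: Heating opens the strained cyclobutenone by a conrotatory 4π electrocyclic reaction that breaks the C(=O)–C(OH) bond; the donor hydroxyl turns outward and the isopropenyl group inward, so dienylketene 13 has the (Z) geometry in which the ketene carbon and the alkene CH2 face each other. A disrotatory 6π electrocyclisation joins these two carbons, the only new skeletal bond, and closes ring C as a six-membered carbocycle (dienone 14), which enolises to the hydroquinone with gain of aromaticity and loss of ring strain. This is the Moore rearrangement of 4-alkenyl-4-hydroxycyclobutenones, well known for the 3-alkoxy members of the class, of which the 3-aryloxy compound is a spectator variation. No stereocentre is formed and the racemic carbinol centre of 12 vanishes. The step needs torquoselectivity and a faithful transfer of the substituent map: the first is secured by the electronic outward preference of the oxygen donor, the second by the ring itself, because the carbinol carbon (future lactone oxygen) is flanked by the aryloxy carbon and by the methyl-bearing alkene carbon while the ketene carbonyl becomes the para hydroxyl. Oxygen is excluded so that the electron-rich hydroquinone is not carried on to the quinone, and ester, dithiane and methyl ether are inert at this temperature.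

Step 9
Reactants: 15 hydroquinone methyl ester from step 8
Product: 16 2-(2,5-dihydroxy-3-methylphenoxy)-3-(1,3-dithian-2-yl)-4-methoxy-6-methylbenzoic acid
Conditions: LiI, pyridine, reflux, Ar; then 1 M HCl
Reagents that add atoms: none
Why: SN2 dealkylation by iodide attacks the methyl carbon and so bypasses the di-ortho-substituted carbonyl, and the nearly neutral medium avoids both air oxidation of a hydroquinone anion and a base-induced Smiles migration of ring A between the two neighbouring oxygens.

Step 10
Reactants: 16 hydroxy acid from step 9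
Product: 17 4-(1,3-dithian-2-yl)-7-hydroxy-3-methoxy-1,9-dimethyl-11H-dibenzo[b,e][1,4]dioxepin-11-one
Conditions: DCC, DMAP (cat.), CH2Cl2 (2 mM, slow addition), rt
Reagents that add atoms: none
Why: Steglich-type carbodiimide lactonisation, the classical depsidone closure of 2-(2-hydroxyphenoxy)benzoic acids, in which only the hydroxyl ortho to the ether oxygen can reach the activated carboxyl within the molecule (seven-membered ring B), high dilution holds back acylation of the other phenol, and the non-acidic activation excludes Friedel–Crafts attack of the acyl carbon on ring C.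

Step 11
Reactants: 17 dithiane-masked depsidone phenol
Product: 18 7-hydroxy-3-methoxy-1,9-dimethyl-11-oxo-11H-dibenzo[b,e][1,4]dioxepine-4-carbaldehyde
Conditions: MeI, CaCO3, MeCN/H2O, 45 °C
Reagents that add atoms: water, O
Why: Alkylative dithiane hydrolysis (S-methylation, opening to the aryl-stabilised thionium ion, capture by water) is non-oxidative and so spares the free phenol, and it is placed after closure of ring B so that no ortho-phenoxide ever faces a ring A activated by two carbonyl groups.

Step 12
Reactants: 18 depsidone aldehyde phenol; 19 3-methylbut-2-enoic acid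
Product: 22 mollicellin B methyl ether (the target with OCH3 in place of the ring A hydroxyl), via aryl senecioate 20 (not isolated), via hydroxyaryl enone 21 (not isolated)
Conditions: P2O5/MeSO3H (1:10 w/w), 60 °C
Reagents that add atoms: none
Why: One-pot chromanone annulation (esterification, Fries-type acyl shift, oxa-Michael closure) as established for 3,4-dialkoxyphenols, which are acylated para to the 3-oxygen and not between the oxygens, so that here the carbon between hydroxyl and methyl should react, ring A being switched off by its formyl and lactone carbonyls and the methyl ether being stable to the acid.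

Step 13
Reactants: 22 mollicellin B methyl ether
Product: 23 mollicellin B
Conditions: BCl3, CH2Cl2, −78 to 0 °C; then H2O
Reagents that add atoms: none
Why: Chelation-assisted ether cleavage in which BCl3 binds the formyl oxygen and the neighbouring methoxy oxygen and chloride removes the methyl group at low temperature, conditions under which the aryl lactone, the diaryl ether and the 2,2-dimethylchromanone should persist.

Compound list
1 | methyl orsellinate (methyl 2,4-dihydroxy-6-methylbenzoate) | Cc1cc(O)cc(O)c1C(=O)OC | starting material
2 | methyl 2-hydroxy-4-methoxy-6-methylbenzoate | Cc1cc(OC)cc(O)c1C(=O)OC | intermediate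
3 | methyl 3-formyl-2-hydroxy-4-methoxy-6-methylbenzoate | Cc1cc(OC)c(C=O)c(O)c1C(=O)OC | intermediate
4 | methyl 3-(1,3-dithian-2-yl)-2-hydroxy-4-methoxy-6-methylbenzoate | Cc1cc(OC)c(C2SCCCS2)c(O)c1C(=O)OC | intermediate
5 | diisopropyl squarate (3,4-diisopropoxycyclobut-3-ene-1,2-dione) | CC(C)OC1=C(OC(C)C)C(=O)C1=O | starting material
6 | rac-4-hydroxy-2,3-diisopropoxycyclobut-2-en-1-one | CC(C)OC1=C(OC(C)C)C(=O)C1O | intermediate
7 | 3-isopropoxycyclobut-3-ene-1,2-dione | CC(C)OC1=CC(=O)C1=O | intermediate
8 | semisquaric acid (3-hydroxycyclobut-3-ene-1,2-dione) | OC1=CC(=O)C1=O | intermediate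
9 | semisquaric chloride (3-chlorocyclobut-3-ene-1,2-dione) | ClC1=CC(=O)C1=O | intermediate
10 | methyl 3-(1,3-dithian-2-yl)-2-[(3,4-dioxocyclobut-1-en-1-yl)oxy]-4-methoxy-6-methylbenzoate | COC(=O)c1c(C)cc(OC)c(C2SCCCS2)c1OC1=CC(=O)C1=O | intermediate
11 | isopropenylmagnesium bromide | C=C(C)[Mg]Br | starting material
12 | rac-methyl 3-(1,3-dithian-2-yl)-2-{[4-hydroxy-3-oxo-4-(prop-1-en-2-yl)cyclobut-1-en-1-yl]oxy}-4-methoxy-6-methylbenzoate | C=C(C)C1(O)C(=O)C=C1Oc1c(C2SCCCS2)c(OC)cc(C)c1C(=O)OC | intermediate
13 | methyl 3-(1,3-dithian-2-yl)-2-{[(3Z)-4-hydroxy-5-methyl-1-oxohexa-1,3,5-trien-3-yl]oxy}-4-methoxy-6-methylbenzoate (dienylketene) | O=C=C/C(Oc1c(C2SCCCS2)c(OC)cc(C)c1C(=O)OC)=C(\C(C)=C)O | intermediate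
14 | methyl 3-(1,3-dithian-2-yl)-2-[(6-hydroxy-5-methyl-3-oxocyclohexa-1,5-dien-1-yl)oxy]-4-methoxy-6-methylbenzoate (cyclohexadienone) | O=C1C=C(Oc2c(C3SCCCS3)c(OC)cc(C)c2C(=O)OC)C(O)=C(C)C1 | intermediate
15 | methyl 2-(2,5-dihydroxy-3-methylphenoxy)-3-(1,3-dithian-2-yl)-4-methoxy-6-methylbenzoate | Cc1cc(O)cc(Oc2c(C3SCCCS3)c(OC)cc(C)c2C(=O)OC)c1O | intermediate
16 | 2-(2,5-dihydroxy-3-methylphenoxy)-3-(1,3-dithian-2-yl)-4-methoxy-6-methylbenzoic acid | Cc1cc(O)cc(Oc2c(C3SCCCS3)c(OC)cc(C)c2C(=O)O)c1O | intermediate
17 | 4-(1,3-dithian-2-yl)-7-hydroxy-3-methoxy-1,9-dimethyl-11H-dibenzo[b,e][1,4]dioxepin-11-one | Cc1cc(OC)c(C3SCCCS3)c2c1C(=O)Oc1c(C)cc(O)cc1O2 | intermediate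
18 | 7-hydroxy-3-methoxy-1,9-dimethyl-11-oxo-11H-dibenzo[b,e][1,4]dioxepine-4-carbaldehyde | Cc1cc(OC)c(C=O)c2c1C(=O)Oc1c(C)cc(O)cc1O2 | intermediate
19 | 3-methylbut-2-enoic acid | CC(C)=CC(=O)O | starting material
20 | 7-O-(3-methylbut-2-enoyl) ester of 18 (aryl senecioate) | Cc1cc(OC)c(C=O)c2c1C(=O)Oc1c(C)cc(OC(=O)C=C(C)C)cc1O2 | intermediate
21 | 8-(3-methylbut-2-enoyl) derivative of 18 (ortho-hydroxyaryl enone) | Cc1cc(OC)c(C=O)c2c1C(=O)Oc1c(C)c(C(=O)C=C(C)C)c(O)cc1O2 | intermediate
22 | mollicellin B methyl ether | Cc1cc(OC)c(C=O)c2c1C(=O)Oc1c(cc3c(c1C)C(=O)CC(C)(C)O3)O2 | intermediate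
23 | mollicellin B | Cc1cc(O)c(C=O)c2c1C(=O)Oc1c(cc3c(c1C)C(=O)CC(C)(C)O3)O2 | target

Total step count: 13. Longest linear sequence: 11 steps (1, 2, 3, 6, 7, 8, 9, 10, 11, 12, 13).

Steps most likely to fail

Step 12.
- **What may go wrong:** Acylation may occur at the ring C carbon between the hydroxyl and the ether oxygen. The arene may be alkylated by the β-carbon of the protonated acid in place of acylation. The hindered lactone may ionise in the strong acid, with closure of its acyl carbon onto ring C. The protonated aldehyde may condense with a phenol.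
- **Fallback:** Ring D is built before ring B, and no unsaturated acid meets strong acid. The fallback sets out from 15 and comes back at 22. Nencki-type C-acetylation of 15 with AcOH/BF3·OEt2 at 80 °C should go para to the aryloxy oxygen, away from the still freely rotating, bulky ring A. It should give methyl 2-(4-acetyl-2,5-dihydroxy-3-methylphenoxy)-3-(1,3-dithian-2-yl)-4-methoxy-6-methylbenzoate F1. Kabbe condensation with acetone and pyrrolidine in MeOH closes ring D to methyl 3-(1,3-dithian-2-yl)-2-[(6-hydroxy-2,2,5-trimethyl-4-oxochroman-7-yl)oxy]-4-methoxy-6-methylbenzoate F2. LiI in refluxing pyridine gives 3-(1,3-dithian-2-yl)-2-[(6-hydroxy-2,2,5-trimethyl-4-oxochroman-7-yl)oxy]-4-methoxy-6-methylbenzoic acid F3. DCC/DMAP now meets a single phenol and closes ring B to the dithiane of mollicellin B methyl ether F4. MeI/CaCO3 in aqueous MeCN then releases the aldehyde 22.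

Step 7.
- **What may go wrong:** The reagent may attack the aryloxy-bearing carbon and expel the phenoxide, or add to the less hindered vinylogous ester carbonyl. The vinylogous aryl ester may solvolyse, or the alkoxide may suffer ring cleavage, during quench and isolation.
- **Fallback:** It sets out from 10 and comes back at 15. Reagent 11 is first transmetallated with anhydrous CeCl3 to a less basic, strictly carbonyl-selective organocerium reagent. The resulting alkoxide is not protonated but silylated in the flask with Me3SiCl. This gives rac-methyl 3-(1,3-dithian-2-yl)-4-methoxy-6-methyl-2-{[3-oxo-4-(prop-1-en-2-yl)-4-(trimethylsilyloxy)cyclobut-1-en-1-yl]oxy}benzoate F5. The same thermal ring expansion in degassed toluene, with the silyloxy group turning outward, gives methyl 3-(1,3-dithian-2-yl)-2-[5-hydroxy-3-methyl-2-(trimethylsilyloxy)phenoxy]-4-methoxy-6-methylbenzoate F6. Bu4NF/AcOH in THF removes the silyl group to give 15.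

Step 6.
- **What may go wrong:** The labile monochloride may hydrolyse or oligomerise on concentration. O-acylation of the doubly flanked, chelated phenoxide may be sluggish.
- **Fallback:** It sets out from 4 and comes back at 10. Squaric acid with (COCl)2 and catalytic DMF gives the crystalline, storable 3,4-dichlorocyclobut-3-ene-1,2-dione F7. One equivalent of the sodium salt of 4 displaces one chloride at −78 °C. This gives methyl 2-[(2-chloro-3,4-dioxocyclobut-1-en-1-yl)oxy]-3-(1,3-dithian-2-yl)-4-methoxy-6-methylbenzoate F8. Reduction of the remaining vinylogous acyl chloride with Bu3SnH and catalytic Pd(PPh3)4 in THF, in the manner of the acid chloride to aldehyde reduction, gives 10.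

Further compounds
F1 | step 12 | methyl 2-(4-acetyl-2,5-dihydroxy-3-methylphenoxy)-3-(1,3-dithian-2-yl)-4-methoxy-6-methylbenzoate | CC(=O)c1c(O)cc(Oc2c(C3SCCCS3)c(OC)cc(C)c2C(=O)OC)c(O)c1C
F2 | step 12 | methyl 3-(1,3-dithian-2-yl)-2-[(6-hydroxy-2,2,5-trimethyl-4-oxochroman-7-yl)oxy]-4-methoxy-6-methylbenzoate | CC1(C)CC(=O)c2c(C)c(O)c(Oc3c(C4SCCCS4)c(OC)cc(C)c3C(=O)OC)cc2O1
F3 | step 12 | 3-(1,3-dithian-2-yl)-2-[(6-hydroxy-2,2,5-trimethyl-4-oxochroman-7-yl)oxy]-4-methoxy-6-methylbenzoic acid | CC1(C)CC(=O)c2c(C)c(O)c(Oc3c(C4SCCCS4)c(OC)cc(C)c3C(=O)O)cc2O1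
F4 | step 12 | dithiane of mollicellin B methyl ether | Cc1cc(OC)c(C4SCCCS4)c2c1C(=O)Oc1c(cc3c(c1C)C(=O)CC(C)(C)O3)O2
F5 | step 7 | rac-methyl 3-(1,3-dithian-2-yl)-4-methoxy-6-methyl-2-{[3-oxo-4-(prop-1-en-2-yl)-4-(trimethylsilyloxy)cyclobut-1-en-1-yl]oxy}benzoate | C=C(C)C1(O[Si](C)(C)C)C(=O)C=C1Oc1c(C2SCCCS2)c(OC)cc(C)c1C(=O)OC
F6 | step 7 | methyl 3-(1,3-dithian-2-yl)-2-[5-hydroxy-3-methyl-2-(trimethylsilyloxy)phenoxy]-4-methoxy-6-methylbenzoate | Cc1cc(O)cc(Oc2c(C3SCCCS3)c(OC)cc(C)c2C(=O)OC)c1O[Si](C)(C)C
F7 | step 6 | 3,4-dichlorocyclobut-3-ene-1,2-dione | ClC1=C(Cl)C(=O)C1=O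
F8 | step 6 | methyl 2-[(2-chloro-3,4-dioxocyclobut-1-en-1-yl)oxy]-3-(1,3-dithian-2-yl)-4-methoxy-6-methylbenzoate | COC(=O)c1c(C)cc(OC)c(C2SCCCS2)c1OC1=C(Cl)C(=O)C1=O
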